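**Retrosynthetic overview** (carotenoid numbering; the two end groups are identical)

1. The C40 skeleton is cut at C11=C12 and C11'=C12' into two C15 phosphonium salts and the C10 trienedial (double Wittig); the 4,4'-sulfates are put on last, on the free tetrol.
2. The C15 salt comes from a C10 end-group lactol and a C5 phosphonate (Horner–Wadsworth–Emmons at C7=C8).
3. Enabling feature: on ring C1–C6 the oxygen on C3 and the side-chain carbon C7 on C6 are 1,4-cis, so O3 and C7 can be tied as an O–C(=O) bridge; the end group is then a 2-oxabicyclo[2.2.2]octan-3-one.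
4. That cage is the [4+2] adduct of a 2-pyrone (C3–C4–C5–C6, the ring oxygen and C7; its C3 ester is a temporary chelating group) and isobutylene (C1 with both methyls, and C2). One step forms C2–C3, C1–C6, the carbocycle and the C3/C6 stereocentres; C4–OH and C5–H then enter together by hydroboration of C4=C5 from the lactone face.
5. Ring order: pyrone ring (step 2), then the cyclohexene ring together with the lactone cage (step 3); the cage is opened again in steps 7 and 8.

Key step: step 3

Remark: the target is drawn as the free bis(hydrogen sulfate), so the last step ends with a cold cation exchange to the acid form; in practice the compound would be stored as its disodium salt.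

**Step 1**
Reactants: 1 dimethyl malonate; 2 4,4-dimethoxybutan-2-one
Product: 3 dimethyl 2-(4,4-dimethoxybutan-2-ylidene)malonate
Conditions: TiCl4 (2 equiv), pyridine (4 equiv), THF, 0 °C → rt
Reagents that add atoms: none
Why: Knoevenagel condensation of a malonate with a ketone under TiCl4/pyridine activation, with the buffered medium expected to spare the dimethyl acetal; no stereocentre is formed.

**Step 2**
Reactants: 3 dimethyl 2-(4,4-dimethoxybutan-2-ylidene)malonate
Product: 5 methyl 4-methyl-2-oxo-2H-pyran-3-carboxylate, via aldehyde 4 (not isolated)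
Conditions: 88% aq. HCO2H, 70 °C
Reagents that add atoms: water, O
Why: Acid hydrolysis of the acetal gives aldehyde 4, whose dienol lactonises onto the cis ester with loss of methanol (2-pyrone annulation of an alkylidene malonate); no stereocentre is formed.

**Step 3**
Reactants: 5 methyl 4-methyl-2-oxo-2H-pyran-3-carboxylate; 6 2-methylpropene (isobutylene)
Product: 7 methyl (1R,4S)-5,8,8-trimethyl-3-oxo-2-oxabicyclo[2.2.2]oct-5-ene-4-carboxylate
Conditions: 6 (10 equiv), [Cu(t-Bu-box)](SbF6)2 (10 mol %, enantiomer giving (1R,4S)-7; from CuCl2, AgSbF6 and 2,2'-(propane-2,2-diyl)bis(4-tert-butyl-4,5-dihydrooxazole)), 4 Å MS, CH2Cl2, −20 → 0 °C, sealed tube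
Reagents that add atoms: none
Why: Proposed new method: chelation of the lactone and ester carbonyls of 5 by the divalent copper bis(oxazoline) cation lowers the pyrone LUMO, so that the CH2 terminus of isobutylene bonds to pyrone C6 (the future C3) while the developing tertiary cation at CMe2 is captured by the copper-bound enolate carbon, pyrone C3 (the future C6), in a concerted but highly asynchronous inverse-electron-demand Diels–Alder reaction. The closest known reaction types are the copper–bis(oxazoline) and lanthanide–BINOL catalysed asymmetric inverse-demand cycloadditions of 3-carboalkoxy-2-pyrones with enol ethers, styrenes and indenes, and the copper–bis(oxazoline) catalysed ene reactions of isobutylene with chelating dicarbonyl electrophiles; pairing a 2-pyrone with a simple 1,1-dialkylethylene is the new element. The carbocyclic six-membered ring (C1–C6 of the end group) is closed by an intermolecular [4+2] cycloaddition, suprafacial on both partners, and the 2-oxabicyclo[2.2.2]octene cage arises with it. The two new stereocentres are the bridgeheads: their cis relationship (O on C3 and the carbonyl carbon C7 on C6 on one ring face) is fixed by the lactone bridge of the pyrone and their absolute sense by the tert-butyl groups of the ligand, which leave one face of the square-planar chelate open; C1 carries two methyl groups, so there is no endo/exo issue. The step needs regioselectivity (CH2 to pyrone C6, CMe2 to pyrone C3), secured by matching the most electrophilic pyrone terminus with the nucleophilic, less substituted alkene terminus, and it needs ring closure to outrun proton loss (ene adduct) and loss of CO2 from the adduct, which low temperature and the non-basic SbF6 counter-ion should secure. Both ligand antipodes are commercial, and the facial sense is to be established on a first run.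

**Step 4**
Reactants: 7 methyl (1R,4S)-5,8,8-trimethyl-3-oxo-2-oxabicyclo[2.2.2]oct-5-ene-4-carboxylate
Product: 9 (1R,4S)-5,8,8-trimethyl-3-oxo-2-oxabicyclo[2.2.2]oct-5-ene-4-carboxylic acid, via lithium carboxylate 8 (not isolated)
Conditions: LiI (3 equiv), EtOAc, reflux, dark; then 1 M HCl
Reagents that add atoms: none
Why: SN2 dealkylation of the methyl ester by iodide attacks only the O-methyl carbon, so the lactone (whose O-alkyl carbon is a bridgehead) and both stereocentres are untouched.

**Step 5**
Reactants: 9 (1R,4S)-5,8,8-trimethyl-3-oxo-2-oxabicyclo[2.2.2]oct-5-ene-4-carboxylic acid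
Product: 12 (1R,4S)-5,8,8-trimethyl-2-oxabicyclo[2.2.2]oct-5-en-3-one, via acid chloride 10 (not isolated), via thiohydroxamate ester 11 (not isolated)
Conditions: (COCl)2, cat. DMF, CH2Cl2, 0 °C → rt; then sodium 2-thioxopyridin-1(2H)-olate (NaC5H4NOS), cat. DMAP, t-BuSH, PhH, hν (tungsten lamp), 25–40 °C
Reagents that add atoms: none
Why: Barton reductive decarboxylation: the bridgehead radical cannot invert inside the bicycle and takes hydrogen from t-BuSH, so hydrogen replaces the carboxyl group with the configuration of the future C6 fixed.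

**Step 6**
Reactants: 12 (1R,4S)-5,8,8-trimethyl-2-oxabicyclo[2.2.2]oct-5-en-3-one
Product: 14 (1R,4R,7S,8R)-7-hydroxy-5,5,8-trimethyl-2-oxabicyclo[2.2.2]octan-3-one, via alkylborane 13 (not isolated)
Conditions: BH3·THF (1.2 equiv), THF, 0 °C; then 30% H2O2, aq. NaOAc, 0 °C → rt
Reagents that add atoms: hydrogen peroxide, OO
Why: Hydroboration–oxidation: borane adds syn and anti-Markovnikov from the open alkene face beside the unsubstituted lactone bridge (the other face is blocked by a methyl of the CMe2 bridge), so OH at the future C4 and H at the future C5 both enter syn to the lactone oxygen and the C5 methyl is pushed to the opposite face.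

**Step 7**
Reactants: 14 (1R,4R,7S,8R)-7-hydroxy-5,5,8-trimethyl-2-oxabicyclo[2.2.2]octan-3-one
Product: 15 (1R,4R,7S,8R)-5,5,8-trimethyl-2-oxabicyclo[2.2.2]octane-3,7-diol (lactol, both C3 epimers, in equilibrium with the open hydroxy aldehyde)
Conditions: i-Bu2AlH (2.5 equiv), CH2Cl2, −78 °C; aq. potassium sodium tartrate (KNaC4H4O6) work-up
Reagents that add atoms: none
Why: Partial reduction of a lactone to the lactol with i-Bu2AlH, whose tetrahedral aluminate is stable at −78 °C; no ring stereocentre is touched.

**Step 8**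
Reactants: 15 the lactol of step 7; 16 triethyl 3-methyl-4-phosphonobut-2-enoate (commercial E/Z mixture)
Product: 18 ethyl (2E,4E)-5-[(1R,4R,5S,6R)-4,5-dihydroxy-2,2,6-trimethylcyclohexyl]-3-methylpenta-2,4-dienoate, via lithiated phosphonate 17 (not isolated)
Conditions: 16 (3.5 equiv), LiN(SiMe3)2 (3.3 equiv), THF–DMPU, −78 °C → rt
Reagents that add atoms: none
Why: Horner–Wadsworth–Emmons olefination of the ring-opened hydroxy aldehyde form of the lactol with the vinylogous phosphonate should give the (E)-C7=C8 bond and mainly the (E)-C9=C10 bond, with the two alkoxides as spectators and C6 in its thermodynamically preferred equatorial configuration.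

**Step 9**
Reactants: 18 the dienoate of step 8
Product: 19 (2E,4E)-5-[(1R,4R,5S,6R)-4,5-dihydroxy-2,2,6-trimethylcyclohexyl]-3-methylpenta-2,4-dien-1-ol
Conditions: i-Bu2AlH (5 equiv), CH2Cl2, −78 → 0 °C; aq. KNaC4H4O6 work-up
Reagents that add atoms: none
Why: 1,2-Reduction of a conjugated ester to the allylic alcohol with i-Bu2AlH leaves the diene geometry and the ring stereocentres unchanged.

**Step 10**
Reactants: 19 the C15 triol of step 9
Product: 20 [(2E,4E)-5-[(1R,4R,5S,6R)-4,5-dihydroxy-2,2,6-trimethylcyclohexyl]-3-methylpenta-2,4-dien-1-yl]triphenylphosphonium bromide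
Conditions: PPh3·HBr (1.05 equiv), MeOH, rt, dark
Reagents that add atoms: triphenylphosphine hydrobromide, [Br-].[PH+](c1ccccc1)(c1ccccc1)c1ccccc1
Why: Phosphonium salt formation from an allylic alcohol via the pentadienyl cation, which PPh3 captures at the unhindered primary terminus while the saturated secondary diol stays inert.

**Step 11**
Reactants: 20 the C15 phosphonium bromide; 21 (2E,4E,6E)-2,7-dimethylocta-2,4,6-trienedial
Product: 24 (all-E)-(3R,4S,5R,6R,3'R,4'S,5'R,6'R)-5,6,5',6'-tetrahydro-β,β-carotene-3,4,3',4'-tetrol, via phosphorus ylide 22 (not isolated), via C25 aldehyde 23 (not isolated)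
Conditions: 20 (2.2 equiv), 21 (1 equiv), NaOMe (2.3 equiv), MeOH–CH2Cl2, 0 °C → rt, Ar, dark; then EtOH, reflux (Z → E)
Reagents that add atoms: none
Why: Double Wittig olefination of the C10 dialdehyde with two equivalents of the allylic ylide (C15 + C10 + C15 carotenoid assembly) tolerates free hydroxyl groups, and (Z)-isomers at the new C11=C12 bonds are equilibrated thermally to the all-E polyene.

**Step 12**
Reactants: 24 the carotenoid tetrol of step 11
Product: 27 (3R,4S,5R,6R,3'R,4'S,5'R,6'R)-3,3'-dihydroxy-5,6,5',6'-tetrahydro-β,β-carotene-4,4'-diyl bis(hydrogen sulfate) (the target), via bis-stannylene acetal 25 (not isolated), via trimethylammonium salt 26 (not isolated)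
Conditions: Bu2SnO (2.2 equiv), MeOH, reflux, Ar, dark; evaporate; SO3·NMe3 (2.4 equiv), 1,4-dioxane, rt; then sulfonic acid cation-exchange resin (H+ form), MeOH, 0 °C
Reagents that add atoms: sulfur trioxide–trimethylamine complex, C[N+](C)(C)S(=O)(=O)[O-]
Why: Stannylene-acetal-directed regioselective sulfation of a cis-1,2-diol: the equatorial C4 oxygen is the activated one and the axial C3 oxygen is shielded by the syn-axial C1 methyl, so SO3 should go to O4 without touching any stereocentre.

**Compound list**

1 | dimethyl malonate | COC(=O)CC(=O)OC | starting material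
2 | 4,4-dimethoxybutan-2-one | CC(=O)CC(OC)OC | starting material
3 | dimethyl 2-(4,4-dimethoxybutan-2-ylidene)malonate | COC(=O)C(C(=O)OC)=C(C)CC(OC)OC | intermediate
4 | dimethyl 2-(4-oxobutan-2-ylidene)malonate | COC(=O)C(C(=O)OC)=C(C)CC=O | intermediate (not isolated)
5 | methyl 4-methyl-2-oxo-2H-pyran-3-carboxylate | COC(=O)C1=C(C)C=COC1=O | intermediate
6 | 2-methylpropene (isobutylene) | CC(C)=C | starting material
7 | methyl (1R,4S)-5,8,8-trimethyl-3-oxo-2-oxabicyclo[2.2.2]oct-5-ene-4-carboxylate | O=C2[C@]1(C(=O)OC)C(C)=C[C@H](O2)CC1(C)C | intermediate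
8 | lithium salt of acid 9 | O=C2[C@]1(C(=O)[O-])C(C)=C[C@H](O2)CC1(C)C.[Li+] | intermediate (not isolated)
9 | (1R,4S)-5,8,8-trimethyl-3-oxo-2-oxabicyclo[2.2.2]oct-5-ene-4-carboxylic acid | O=C2[C@]1(C(=O)O)C(C)=C[C@H](O2)CC1(C)C | intermediate
10 | acid chloride of 9 (bridgehead configuration as in 9) | O=C2[C@]1(C(=O)Cl)C(C)=C[C@H](O2)CC1(C)C | intermediate (not isolated)
11 | 2-thioxopyridin-1(2H)-yl ester of 9 (bridgehead configuration as in 9) | O=C2[C@]1(C(=O)ON3C=CC=CC3=S)C(C)=C[C@H](O2)CC1(C)C | intermediate (not isolated)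
12 | (1R,4S)-5,8,8-trimethyl-2-oxabicyclo[2.2.2]oct-5-en-3-one | O=C2[C@@H]1C(C)=C[C@H](O2)CC1(C)C | intermediate
13 | alkylborane of 12 (BH2 on the future C4, syn to the lactone bridge; H on the future C5 on the same face) | O=C2[C@@H]1[C@@H](C)[C@H](B)[C@H](O2)CC1(C)C | intermediate (not isolated)
14 | (1R,4R,7S,8R)-7-hydroxy-5,5,8-trimethyl-2-oxabicyclo[2.2.2]octan-3-one | O=C2[C@@H]1[C@@H](C)[C@H](O)[C@H](O2)CC1(C)C | intermediate
15 | (1R,4R,7S,8R)-5,5,8-trimethyl-2-oxabicyclo[2.2.2]octane-3,7-diol (lactol, C3 epimers) | OC2[C@@H]1[C@@H](C)[C@H](O)[C@H](O2)CC1(C)C | intermediate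
16 | triethyl 3-methyl-4-phosphonobut-2-enoate (E/Z mixture) | CCOC(=O)C=C(C)CP(=O)(OCC)OCC | starting material
17 | lithium salt of the carbanion of 16 | CCOC(=O)C=C(C)[CH-]P(=O)(OCC)OCC.[Li+] | intermediate (not isolated)
18 | ethyl (2E,4E)-5-[(1R,4R,5S,6R)-4,5-dihydroxy-2,2,6-trimethylcyclohexyl]-3-methylpenta-2,4-dienoate | CCOC(=O)/C=C(C)/C=C/[C@@H]1[C@@H](C)[C@H](O)[C@H](O)CC1(C)C | intermediate
19 | (2E,4E)-5-[(1R,4R,5S,6R)-4,5-dihydroxy-2,2,6-trimethylcyclohexyl]-3-methylpenta-2,4-dien-1-ol | OC/C=C(C)/C=C/[C@@H]1[C@@H](C)[C@H](O)[C@H](O)CC1(C)C | intermediate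
20 | [(2E,4E)-5-[(1R,4R,5S,6R)-4,5-dihydroxy-2,2,6-trimethylcyclohexyl]-3-methylpenta-2,4-dien-1-yl]triphenylphosphonium bromide | [Br-].c1ccccc1[P+](c1ccccc1)(c1ccccc1)C/C=C(C)/C=C/[C@@H]1[C@@H](C)[C@H](O)[C@H](O)CC1(C)C | intermediate
21 | (2E,4E,6E)-2,7-dimethylocta-2,4,6-trienedial | O=C/C(C)=C/C=C/C=C(C)/C=O | starting material
22 | ylide of 20 | c1ccccc1P(c1ccccc1)(c1ccccc1)=C/C=C(C)/C=C/[C@@H]1[C@@H](C)[C@H](O)[C@H](O)CC1(C)C | intermediate (not isolated)
23 | all-E C25 aldehyde (product of the first Wittig condensation; one end group of 24, formyl at C12') | O=C/C(C)=C/C=C/C=C(C)/C=C/C=C(C)/C=C/[C@@H]1[C@@H](C)[C@H](O)[C@H](O)CC1(C)C | intermediate (not isolated)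
24 | (all-E)-(3R,4S,5R,6R,3'R,4'S,5'R,6'R)-5,6,5',6'-tetrahydro-β,β-carotene-3,4,3',4'-tetrol | CC(/C=C/C=C(C)/C=C/[C@@H]1[C@@H](C)[C@H](O)[C@H](O)CC1(C)C)=C\C=C\C=C(C)\C=C\C=C(C)\C=C\[C@@H]1[C@@H](C)[C@H](O)[C@H](O)CC1(C)C | intermediate
25 | 3,4:3',4'-bis-O-(dibutylstannylene) acetal of 24 | CC(/C=C/C=C(C)/C=C/[C@@H]1[C@@H](C)[C@@H]2O[Sn](CCCC)(CCCC)O[C@@H]2CC1(C)C)=C\C=C\C=C(C)\C=C\C=C(C)\C=C\[C@@H]1[C@@H](C)[C@@H]2O[Sn](CCCC)(CCCC)O[C@@H]2CC1(C)C | intermediate (not isolated)
26 | bis(trimethylammonium) salt of 27 | CC(/C=C/C=C(C)/C=C/[C@@H]1[C@@H](C)[C@H](OS(=O)(=O)[O-])[C@H](O)CC1(C)C)=C\C=C\C=C(C)\C=C\C=C(C)\C=C\[C@@H]1[C@@H](C)[C@H](OS(=O)(=O)[O-])[C@H](O)CC1(C)C.C[NH+](C)C.C[NH+](C)C | intermediate (not isolated)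
27 | (3R,4S,5R,6R,3'R,4'S,5'R,6'R)-3,3'-dihydroxy-5,6,5',6'-tetrahydro-β,β-carotene-4,4'-diyl bis(hydrogen sulfate) | CC(/C=C/C=C(C)/C=C/[C@@H]1[C@@H](C)[C@H](OS(=O)(=O)O)[C@H](O)CC1(C)C)=C\C=C\C=C(C)\C=C\C=C(C)\C=C\[C@@H]1[C@@H](C)[C@H](OS(=O)(=O)O)[C@H](O)CC1(C)C | target

**Step count and risks**

Total step count: 12. Longest linear sequence: 12 steps (1 and 2 to 27); 6, 16 and 21 are bought.

Steps most likely to fail:

1. Step 3 (the step that carries the label "Proposed new method:"). What may go wrong: the chelated pyrone may not be electrophilic enough to engage isobutylene, the alkene may be lost to cationic oligomerisation, the polar transition state may shed a proton to give an ene-type adduct instead of closing the ring, or the two pyrone faces may not be told apart. Fallback (known chemistry; sets out from 5 and 6, returns at 9): the uncatalysed cycloaddition of 5 with 6 under 10–12 kbar in CH2Cl2 at 25–40 °C, the established way of adding weakly activated alkenes to 2-pyrones without loss of CO2, should give the racemic adduct methyl (1RS,4SR)-5,8,8-trimethyl-3-oxo-2-oxabicyclo[2.2.2]oct-5-ene-4-carboxylate F1. LiI in EtOAc as in step 4 should give the racemic acid (1RS,4SR)-5,8,8-trimethyl-3-oxo-2-oxabicyclo[2.2.2]oct-5-ene-4-carboxylic acid F2. Classical resolution by crystallisation with 1-phenylethylamine (the enantiomer whose salt with 9 proves less soluble) should give the 1-phenylethylammonium salt of 9 F3, and 1 M HCl releases 9. Absolute control thus moves from the catalyst to a resolution through the carboxyl group that the activating ester leaves behind.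

2. Step 6. What may go wrong: borane may reduce the lactone, the β-acyloxy alkylborane may fragment by elimination before it is oxidised, or approach from the CMe2 side may erode the C4/C5 configuration. Fallback (sets out from 12, returns at 14): epoxidation with mCPBA (NaHCO3, CH2Cl2, 0 °C) from the lactone face should give the 5,6-epoxide of 12 with the oxirane oxygen syn to the lactone bridge F4. Epoxide-to-allylic-alcohol isomerisation with Et2Al(NC9H18) (diethylaluminium 2,2,6,6-tetramethylpiperidide, from Et2AlCl and LiNC9H18; benzene, 0 °C) removes a proton of the methyl group and should give 7-hydroxy-5,5-dimethyl-8-methylidene-2-oxabicyclo[2.2.2]octan-3-one (hydroxyl syn to the lactone bridge) F5. Hydroxyl-directed hydrogenation with [Ir(cod)(PCy3)(py)]PF6 (H2, CH2Cl2) then delivers hydrogen to the future C5 on the face of the hydroxyl and gives 14. Oxygen and hydrogen thus arrive in separate steps without borane.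

3. Step 12. What may go wrong: incomplete discrimination between O3 and O4 in the sulfation, or degradation of the polyene during stannylene formation. Fallback (sets out from 24, returns at 27): trimethyl orthoacetate with cat. pyridinium p-toluenesulfonate (CH2Cl2, rt) should give the 3,4:3',4'-bis-O-(1-methoxyethylidene) derivative of 24 F6. Mild aqueous acid (80% AcOH, 0 °C → rt) opens a cis-diol orthoester to the axial ester and should give the 3,3'-di-O-acetate of 24 F7 with both equatorial C4 hydroxyls free. SO3·pyridine (pyridine–DMF, rt) should give the 3,3'-di-O-acetyl 4,4'-bis(hydrogen sulfate) F8. K2CO3 in MeOH removes the acetates, and the same cold cation exchange gives 27.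

**Further compounds**

F1 | step 3 | methyl (1RS,4SR)-5,8,8-trimethyl-3-oxo-2-oxabicyclo[2.2.2]oct-5-ene-4-carboxylate (racemate) | O=C2C1(C(=O)OC)C(C)=CC(O2)CC1(C)C
F2 | step 3 | (1RS,4SR)-5,8,8-trimethyl-3-oxo-2-oxabicyclo[2.2.2]oct-5-ene-4-carboxylic acid (racemate) | O=C2C1(C(=O)O)C(C)=CC(O2)CC1(C)C
F3 | step 3 | 1-phenylethylammonium salt of 9 (one amine enantiomer, whose configuration the SMILES omits) | O=C2[C@]1(C(=O)[O-])C(C)=C[C@H](O2)CC1(C)C.CC([NH3+])c1ccccc1
F4 | step 6 | 5,6-epoxide of 12, oxirane oxygen syn to the lactone bridge | O=C2[C@@H]1[C@]3(C)O[C@@H]3[C@H](O2)CC1(C)C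
F5 | step 6 | 7-hydroxy-5,5-dimethyl-8-methylidene-2-oxabicyclo[2.2.2]octan-3-one, hydroxyl syn to the lactone bridge | O=C2[C@@H]1C(=C)[C@H](O)[C@H](O2)CC1(C)C
F6 | step 12 | 3,4:3',4'-bis-O-(1-methoxyethylidene) derivative of 24 | CC(/C=C/C=C(C)/C=C/[C@@H]1[C@@H](C)[C@@H]2OC(C)(OC)O[C@@H]2CC1(C)C)=C\C=C\C=C(C)\C=C\C=C(C)\C=C\[C@@H]1[C@@H](C)[C@@H]2OC(C)(OC)O[C@@H]2CC1(C)C
F7 | step 12 | 3,3'-di-O-acetate of 24 | CC(/C=C/C=C(C)/C=C/[C@@H]1[C@@H](C)[C@H](O)[C@H](OC(C)=O)CC1(C)C)=C\C=C\C=C(C)\C=C\C=C(C)\C=C\[C@@H]1[C@@H](C)[C@H](O)[C@H](OC(C)=O)CC1(C)C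
F8 | step 12 | 3,3'-di-O-acetyl 4,4'-bis(hydrogen sulfate) of 24 | CC(/C=C/C=C(C)/C=C/[C@@H]1[C@@H](C)[C@H](OS(=O)(=O)O)[C@H](OC(C)=O)CC1(C)C)=C\C=C\C=C(C)\C=C\C=C(C)\C=C\[C@@H]1[C@@H](C)[C@H](OS(=O)(=O)O)[C@H](OC(C)=O)CC1(C)C
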